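The X left over late in the earlier runs, 1.2 % in alpha and 0 % in epsilon at 25.0 h, is of the size of the scatter, so the late Q of those runs can stand as their final Q.

all flasks: X 0.026 M
- alpha: E 0.073 M; G 0.039 M; run made earlier
- epsilon: E 0.087 M; G 0.039 M; run made earlier
- Saturday's: E 0.0520 M; G 0.0390 M; time 25 h
- Thursday's: E 0.0780 M; G 0.0390 M; time 25 h

| run | time / h | Q / % | X / % | L / % | Z / % | J / % |
|---|---|---|---|---|---|---|
| alpha | 2.00 | 12.7 | 46.1 | 1.6 | 2.3 | 39.4 |
| alpha | 4.00 | 21.7 | 19.3 | 1.4 | 7.0 | 48.8 |
| alpha | 8.00 | 33.3 | 4.9 | 0.6 | 15.5 | 47.1 |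
| alpha | 12.0 | 36.3 | 0.4 | 0.7 | 23.6 | 40.9 |
| alpha | 25.0 | 33.7 | 1.2 | 1.4 | 37.4 | 25.2 |
| epsilon | 5.00 | 25.3 | 8.4 | 0 | 9.1 | 55.0 |
| epsilon | 10.0 | 29.9 | 1.3 | 0.4 | 21.6 | 47.8 |
| epsilon | 15.0 | 30.7 | 1.2 | 1.2 | 31.7 | 38.6 |
| epsilon | 20.0 | 30.0 | 0 | 0.3 | 37.1 | 31.8 |
| epsilon | 25.0 | 29.5 | 0 | 1.1 | 41.9 | 27.4 |

(each reading ± 1 percentage point)

- a species is counted by the X in it: one Q counts as two
- what was read earlier has a scatter of 1 percentage point, one standard deviation

* which of these there is most of at the end, counted by the X in it, Saturday's (Z / J / L / Q)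
* which of these there is most of at the end, counted by the X in it, Thursday's (Z / J / L / Q)
* the largest of these amounts at the end, in percent of the X charged, Saturday's
* the largest of these amounts at the end, in percent of the X charged, Thursday's

1. The main step, X with E to J, counted by itself, sends the charge of X into J, and Q and Z stay at zero.

2. A rival for X comes next: in epsilon, Q reads 29.9 % at 10.0 h and 29.5 % at 25.0 h, so it stays flat once X is down to 1.3 %. Late Q averages 35.0 % in alpha and 30.0 % in epsilon. The rule tried here is a selectivity factor called the even point: the charged [E] multiplied by the share of X in Q and divided by the share of X elsewhere. An even split of X is the zero of this scale, where the charged [E] equals the even point. Alpha gives 0.0393 M and epsilon 0.0373 M, a gap of the size the scatter on Q makes, so the mean 0.0383 M is carried forward. The Q share is then the even point over the even point plus the charged [E], which gives 42.4 % for Saturday's and 32.9 % for Thursday's.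

3. J goes on to Z, and this reckoning simply divides what Q leaves between the two by a share read from the earlier runs. At 25 h, Z as a share of Z plus J reads 59.7 % in alpha and 60.5 % in epsilon. Their mean, 60.1 %, puts Z at 34.6 % in Saturday's and 40.3 % in Thursday's.

4. L, at 1.4 % in alpha and 1.1 % in epsilon at 25.0 h, is of the size of the scatter and is left out. This reckoning therefore has Q leading Saturday's at 42.4 % and Z leading Thursday's at 40.3 %.

5. The forecast names Q at 44 % for Saturday's and Z at 39 % for Thursday's, reasoning “so less E gives more Q”: the same leaders, with its first figure higher than the reckoned one and its second lower.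

6. Saturday's ends with Q leading at 41.7 %, ahead of Z at 34.2 %, and Thursday's ends with Z leading at 40.5 %, ahead of Q at 32.3 %.

    X + E → J (k = 0.0880 L mol⁻¹ min⁻¹)
    G + J → Z (k = 0.0210 L mol⁻¹ min⁻¹)
    X + G → L (k = 0.00170 L mol⁻¹ min⁻¹)
    X + J → Q (k = 0.130 L mol⁻¹ min⁻¹)
    G → D (k = 2.20 × 10⁻⁶ min⁻¹)

7. Saturday's left until 2.5 d still holds Q at 41.8 %, while Z has climbed to 50.0 %, so the lead there passes to Z. The even point taken from the final Q stands at 0.0372 M in Saturday's and at 0.0373 M in Thursday's.

The numbers in the tables stem from a simulated flask on assumed constants, and the scatter is random.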